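**Plan**
1. Cuts: (a) the tert-butyl carbonate mask on the C4 oxygen, removed in the last step; (b) in one operation, the aryl O–acetyl bond and the CH2–CH2 bond between the benzylic carbon and the C12 chain; (c) the C–O bond para to the phenol of o-vanillin.
2. Enabling feature: on the benzene ring the acetate-bearing oxygen (on C1) is ortho to C6, which carries the chain. The unit O–C1–C6–CH2 is therefore a latent o-quinone methide (6-methylidenecyclohexa-2,4-dienone) with an electrophilic exocyclic CH2.
3. Attack of a dodecyl nucleophile at that CH2 rearomatises the ring. This bares only the C1 oxygen, the hindered one of the two hydroquinone oxygens, for acetylation in the same flask.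
4. Forward order: o-vanillin; para-hydroxylation; both phenols to OBoc (ortho one as trigger, para one as protecting group); CHO to CH2OH; cascade with dodecylmagnesium bromide and acetic anhydride; acidolysis of the last Boc group.
5. The arene is bought and no ring is formed. The chain is joined in step 4. The target has no stereocentre and no C=C geometry, so no stereochemistry has to be introduced.

Key step: step 4

Remark: the target SMILES holds no stereocentre, so the compound is achiral and the demand for a single enantiomer is met trivially.

**Step 1**
Reactants: 1 o-vanillin (2-hydroxy-3-methoxybenzaldehyde)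
Product: 3 2,5-dihydroxy-3-methoxybenzaldehyde, via aryl sulfate 2 (not isolated)
Conditions: K2S2O8, aq NaOH, 0–20 °C; then aq HCl, 90 °C
Reagents that add atoms: potassium peroxodisulfate [K+].[K+].[O-]S(=O)(=O)OOS(=O)(=O)[O-]
Why: In the Elbs persulfate oxidation the phenolate attacks the peroxide oxygen through its only free para carbon (C5), and the aryl sulfate formed resists further oxidation until acid hydrolysis sets the hydroquinone free.

**Step 2**
Reactants: 3 2,5-dihydroxy-3-methoxybenzaldehyde
Product: 4 2,5-bis[(tert-butoxycarbonyl)oxy]-3-methoxybenzaldehyde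
Conditions: Boc2O (2.4 equiv), i-Pr2NEt, DMAP (cat.), THF, 0 °C to rt
Reagents that add atoms: di-tert-butyl dicarbonate CC(C)(C)OC(=O)OC(=O)OC(C)(C)C
Why: DMAP-catalysed O-tert-butoxycarbonylation of phenols also works for hindered, chelated salicylaldehyde hydroxyls, so one reagent installs both the ortho trigger and the remote protecting group.

**Step 3**
Reactants: 4 2,5-bis[(tert-butoxycarbonyl)oxy]-3-methoxybenzaldehyde
Product: 5 {2,5-bis[(tert-butoxycarbonyl)oxy]-3-methoxyphenyl}methanol
Conditions: BH3·THF, THF, 0 °C; then pH 7 buffer
Reagents that add atoms: none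
Why: Chemoselective aldehyde reduction with electrophilic borane passes through a non-basic boron alkoxide, so no free alkoxide arises that could start carbonate transfer, and aryl tert-butyl carbonates are inert to borane at 0 °C.

**Step 4**
Reactants: 5 {2,5-bis[(tert-butoxycarbonyl)oxy]-3-methoxyphenyl}methanol; 6 dodecylmagnesium bromide (commercial ether solution)
Product: 10 4-[(tert-butoxycarbonyl)oxy]-2-methoxy-6-tridecylphenyl acetate, via benzylic carbonate phenoxide 7 (not isolated), via o-quinone methide 8 (not isolated), via tridecylphenoxide 9 (not isolated)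
Conditions: 6 (3 equiv), Et2O–THF, −78 to 0 °C; then Ac2O (excess), DMAP (cat.), 0 °C to rt; aqueous work-up
Reagents that add atoms: acetic anhydride CC(=O)OC(C)=O
Why: The first equivalent of 6 deprotonates the benzylic alcohol, the alkoxide takes over the neighbouring aryl Boc group through a six-membered tetrahedral intermediate to give 7, and the magnesium phenoxide of 7 expels tert-butyl carbonate to give o-quinone methide 8. A second equivalent of 6 adds its C1 to the exocyclic CH2 of 8 in a 1,4-sense, driven by rearomatisation, which forms the ArCH2–CH2 bond and gives phenoxide 9, and acetic anhydride then acylates this one oxygen in the same flask. The closest known reaction type is the anionic low-temperature generation of o-quinone methides from o-OBoc salicyl alcohols or aldehydes followed by Grignard conjugate addition, finished here by a plain O-acylation of the phenoxide. No ring is closed and no stereocentre is formed. The step needs site selectivity between the two carbonates and between the two ring oxygens: only the carbonate ortho to the CH2OH lies within reach of the benzylic alkoxide, so the remote carbonate stays on as protecting group and only the hindered oxygen next to OMe is bared for acetylation, the reverse of what direct acylation of the free hydroquinone would favour. Chemoselectivity against carbonyl attack rests on the low temperature and the bulk of the tert-butyl carbonates, and oligomerisation of 8 is held down because it arises slowly in the presence of excess nucleophile.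

**Step 5**
Reactants: 10 4-[(tert-butoxycarbonyl)oxy]-2-methoxy-6-tridecylphenyl acetate
Product: 11 ardisiphenol D (4-hydroxy-2-methoxy-6-tridecylphenyl acetate)
Conditions: TFA, CH2Cl2, 0 °C to rt
Reagents that add atoms: none
Why: Acidolysis of the aryl tert-butyl carbonate (loss of the tert-butyl cation, then decarboxylation) is orthogonal to the aryl acetate, which is stable to anhydrous TFA and cannot migrate intramolecularly to the para oxygen.

**Compound list**
1 | o-vanillin (2-hydroxy-3-methoxybenzaldehyde) | COc1cccc(C=O)c1O | starting material
2 | potassium 3-formyl-4-hydroxy-5-methoxyphenyl sulfate | COc1cc(OS(=O)(=O)[O-])cc(C=O)c1O.[K+] | intermediate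
3 | 2,5-dihydroxy-3-methoxybenzaldehyde | COc1cc(O)cc(C=O)c1O | intermediate
4 | 2,5-bis[(tert-butoxycarbonyl)oxy]-3-methoxybenzaldehyde | COc1cc(OC(=O)OC(C)(C)C)cc(C=O)c1OC(=O)OC(C)(C)C | intermediate
5 | {2,5-bis[(tert-butoxycarbonyl)oxy]-3-methoxyphenyl}methanol | COc1cc(OC(=O)OC(C)(C)C)cc(CO)c1OC(=O)OC(C)(C)C | intermediate
6 | dodecylmagnesium bromide | CCCCCCCCCCCC[Mg]Br | starting material
7 | bromomagnesium 4-[(tert-butoxycarbonyl)oxy]-2-{[(tert-butoxycarbonyl)oxy]methyl}-6-methoxyphenoxide | COc1cc(OC(=O)OC(C)(C)C)cc(COC(=O)OC(C)(C)C)c1O[Mg]Br | intermediate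
8 | 4-[(tert-butoxycarbonyl)oxy]-2-methoxy-6-methylidenecyclohexa-2,4-dien-1-one (o-quinone methide) | C=C1C=C(OC(=O)OC(C)(C)C)C=C(OC)C1=O | intermediate
9 | bromomagnesium 4-[(tert-butoxycarbonyl)oxy]-2-methoxy-6-tridecylphenoxide | CCCCCCCCCCCCCc1cc(OC(=O)OC(C)(C)C)cc(OC)c1O[Mg]Br | intermediate
10 | 4-[(tert-butoxycarbonyl)oxy]-2-methoxy-6-tridecylphenyl acetate | CCCCCCCCCCCCCc1cc(OC(=O)OC(C)(C)C)cc(OC)c1OC(C)=O | intermediate
11 | ardisiphenol D (4-hydroxy-2-methoxy-6-tridecylphenyl acetate) | CCCCCCCCCCCCCc1cc(O)cc(OC)c1OC(C)=O | target

Total step count: 5. Longest linear sequence: 5.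

**Steps most likely to fail**

**Step 4.** Self-condensation of the transient o-quinone methide may outrun the Grignard addition. The Grignard reagent may attack the remote carbonate. Capture of the hindered phenoxide by the anhydride may stay incomplete. The fallback sets out from 3 and comes back at 11.
- The non-chelated 5-OH of 3 should be benzylated selectively (BnBr, K2CO3, acetone) to 5-(benzyloxy)-2-hydroxy-3-methoxybenzaldehyde F1.
- Wittig olefination with the ylide from dodecyltriphenylphosphonium bromide (NaHMDS, more than two equivalents, THF) should make the same carbon–carbon link as a double bond. The product is 4-(benzyloxy)-2-methoxy-6-[(Z)-tridec-1-en-1-yl]phenol F2, whose geometry is of no consequence.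
- Acetylation (Ac2O, pyridine) should give 4-(benzyloxy)-2-methoxy-6-[(Z)-tridec-1-en-1-yl]phenyl acetate F3.
- Hydrogenation (H2, Pd/C, EtOAc) should saturate the alkene and cleave the benzyl ether in one operation to give 11.

**Step 1.** Conversion may be poor, and the electron-rich phenolate may be over-oxidised to polymeric material. The fallback sets out from 1 and comes back at 3.
- Bromination para to the phenol (Br2, NaOAc, AcOH) should give 5-bromo-2-hydroxy-3-methoxybenzaldehyde F4.
- Miyaura borylation (B2pin2, Pd(dppf)Cl2, KOAc, dioxane, 80 °C) should give 2-hydroxy-3-methoxy-5-(4,4,5,5-tetramethyl-1,3,2-dioxaborolan-2-yl)benzaldehyde F5.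
- Oxidation of the C–B bond with trimethylamine N-oxide (CH2Cl2, rt) should give 3. This oxidant should not start a Dakin cleavage of the salicylaldehyde.

**Step 3.** Carbonate transfer may begin early, at the boron alkoxide stage or during the quench, followed by elimination and over-reduction of the benzylic position. The fallback sets out from 3 and comes back at 5, with reduction and protection in the reverse order.
- NaBH4 (EtOH–THF, 0 °C, under N2) should reduce 3 to 2-(hydroxymethyl)-6-methoxybenzene-1,4-diol F6.
- Carbonate formation through the phenoxides only (Boc2O, 2.1 equiv, K2CO3, 18-crown-6 cat., THF, 0 °C) should leave the far less acidic benzylic alcohol free and give 5.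

**Further compounds**
F1 | step 4 | 5-(benzyloxy)-2-hydroxy-3-methoxybenzaldehyde | COc1cc(OCc2ccccc2)cc(C=O)c1O
F2 | step 4 | 4-(benzyloxy)-2-methoxy-6-[(Z)-tridec-1-en-1-yl]phenol | CCCCCCCCCCC/C=C\c1cc(OCc2ccccc2)cc(OC)c1O
F3 | step 4 | 4-(benzyloxy)-2-methoxy-6-[(Z)-tridec-1-en-1-yl]phenyl acetate | CCCCCCCCCCC/C=C\c1cc(OCc2ccccc2)cc(OC)c1OC(C)=O
F4 | step 1 | 5-bromo-2-hydroxy-3-methoxybenzaldehyde | COc1cc(Br)cc(C=O)c1O
F5 | step 1 | 2-hydroxy-3-methoxy-5-(4,4,5,5-tetramethyl-1,3,2-dioxaborolan-2-yl)benzaldehyde | COc1cc(B2OC(C)(C)C(C)(C)O2)cc(C=O)c1O
F6 | step 3 | 2-(hydroxymethyl)-6-methoxybenzene-1,4-diol | COc1cc(O)cc(CO)c1O
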